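Percent of the charge was my unit, counted also on what had not yet gone in.

all flasks: starting material 0.13 M (fed, over 3.0 d)
- midnight: reagent in the second phase 0.26 M; the very flask that is asked about, followed so far
- flask: reagent in the second phase 0.260 M; time 15 d; volume of the second phase over the first 1.0

midnight run (percent of the starting material charged)

| time / h | target / % | starting material / % |
|---|---|---|
| 3.00 | 0 | 4 |
| 6.00 | 0 | 6 |
| 12.0 | 0 | 14 |
| 25.0 | 8 | 26 |
| 40.0 | 17 | 32 |

(each reading ± 1.5 percentage points)

1. the moment within 15 d at which there is most target
2. the amount of target, in percent of the starting material charged, at that time

- in the second phase: reagent in the second phase; everything else is in the first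
- charges count per volume of the first phase; a concentration in a rate is the amount of a species over the volume of its own phase; every rate counts per litre of the first phase
- the earlier runs hold the two phases in the same ratio of volumes as the flask asked about
- percentages count the whole charge, also what has not yet gone in

1. The flask at 40.0 h held starting material 32% and target 17%, with 44.4% of the charge still to be fed.

2. I worked with what was left. Let s be the share of reacted starting material (fed minus found) still present as target, a selectivity on conversion. As a reading, with scatter 1.5 percentage points, s fell from 91.7% at 25.0 h to 72.2% at 40.0 h, so its loss constant λ read 0.0160 h⁻¹.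

3. Extending the last rise of starting material gave 44.8% at the end of the feed, so 55.2% reacted. λ gave s = 43.3%, so target stood near 23.9%. I expected the top soon after 3.0 d.

4. Take the flask near that top.

The forecast said 46% at 4.4 d, on the ground that “Reagent depletion slows both steps”.

The flask topped at 30.4% at 3.56 d, with 48.1% still starting material. At 3.00 d the flask had held 54.8% starting material and 29.1% target, so 45.2% had reacted, below my 55.2%, and s stood at 64.4%, below the 72.2% read at 40.0 h but above my 43.3%: my reckoning parted from the flask on both figures.

    reagent in the reaction phase + target → over-reacted product (k = 0.00152 M⁻¹ min⁻¹)
    2 reagent in the reaction phase → self-condensation product (k = 0.00218 M⁻¹ min⁻¹)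
    reagent in the reaction phase → decomposed reagent (k = 6.95 × 10⁻⁴ min⁻¹)
    target → over-reaction product (k = 2.07 × 10⁻⁴ min⁻¹)
    starting material + reagent in the reaction phase → target (k = 0.0120 M⁻¹ min⁻¹)
    reagent in the reaction phase ⇌ reagent in the second phase, rate k6*([reagent in the reaction phase] - [reagent in the second phase]/K6) per volume of the first phase (partition coefficient = 2.51, kL = 0.00340 min⁻¹)

With 0.33 M of starting material, 56.3% remained at 15.0 d, so 43.7% had reacted; with 0.982% target on that, s stood at 2.25% at that time. The computed top of that flask is 22.1%.

The readings are calculated for substances that don't exist, and the scatter is random.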